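Amounts first. Amber holds 0.400 M of starting material and 0.800 M of reagent, the charge of blue. Starting material is the limiting reagent, so I reckon the share on it. Blue's readings stop at 13 min, but amber is asked at 32 min.

| setting | blue | ochre | green | violet | amber |
|---|---|---|---|---|---|
| starting material | 0.400 M | 0.160 M | 0.400 M | 0.200 M | 0.400 M |
| reagent | 0.800 M | 0.560 M | 1.20 M | 0.800 M | 0.800 M |
| time |  |  |  |  | 32 min |

- blue run (time / min: [target] / M): 1.6: 0.0203; 3.2: 0.0486; 4.9: 0.0725; 6.5: 0.0922; 8.1: 0.1124; 9.8: 0.1295; 11: 0.1446; 13: 0.1586
- ochre run (time / min: [target] / M): 1.6: 0.0065; 3.2: 0.0112; 4.9: 0.0188; 6.5: 0.0221; 8.1: 0.0262; 9.8: 0.0338; 11: 0.0378; 13: 0.0431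
- green run (time / min: [target] / M): 1.6: 0.0384; 3.2: 0.0704; 4.9: 0.1023; 6.5: 0.1344; 8.1: 0.1526; 9.8: 0.1761; 11: 0.1824; 13: 0.1912
- violet run (time / min: [target] / M): 1.6: 0.0103; 3.2: 0.0228; 4.9: 0.0305; 6.5: 0.0401; 8.1: 0.0470; 9.8: 0.0563; 11: 0.0608; 13: 0.0656

(standard deviation of a reading: 0.002 M)

1. reaction order in [reagent] at the outset, round the charge of the blue run, defined at two percent of the starting material turned into target
2. reaction order in [starting material] at the outset, round the charge of the blue run, defined at two percent of the starting material turned into target (one fixed amount of target, the same in the runs compared)
3. target in the amber run at 32 min, as a share of the starting material charged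

- Overall: starting material + reagent -> target.
- Constant volume, constant temperature.
- An order is taken over about fifteen percent of the charge, up and down.

Green has the starting material of blue and more reagent. Their reagent charges stand at 1.50, green over blue. I call this the reagent clock, the minutes of blue that one minute of green is worth at the outset. I test it on the readings. Green reads 0.0704 M at 3.2 min, and blue reads 0.0725 M at 4.9 min. Green reads 0.1344 M at 6.5 min, and blue reads 0.1295 M at 9.8 min. Those times stand in the clock's ratio. A clock equal to the charge ratio points to an order near one in reagent.

So I read amber at 32 min as green at 21.3 min at the latest, since the clock grows as equal amounts of reagent are spent. Reagent spent is at least the target made, so at green's last reading the ratio of reagent remaining is at least 1.66. That later clock puts amber's time at 19.3 min of green, still past green's last reading at 13 min. That last reading is 0.1912 M, or 47.8% of the charge. This is my bound from below, provided target does not fall. For the bound from above, I keep green's slope from 9.8 min to 13 min, 0.00472 M min⁻¹, up to 21.3 min, which gives 57.6%. Green's gain over that span is 0.362 of its gain over the span before. If later spans keep that ratio, the gains sum to 49.9%. I commit to that tightened figure, and in amber I watch for target to flatten near 0.200 M.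

The forecast gives 58%, with orders 0.95 in reagent and 1.15 in starting material, and notes that “green stalls sharply near 0.19 M”. Its share stands above my upper bound.

Amber gives 48.4%, with orders 1.0 in reagent and 1.0 in starting material.

    starting material + reagent → target (0.04452 M⁻¹ min⁻¹)
    target + reagent → side product (0.05940 M⁻¹ min⁻¹)
    starting material + reagent + target → 2 target (0.4236 M⁻² min⁻¹)

That share lies above green's last share and below my tightened figure. At equal target made, green runs 1.5 times as fast as blue, which matches the clock. Blue reaches a quarter of its charge at 7.03 min. Divided by the clock, that puts green's quarter at 4.69 min, and green reads 0.1023 M at 4.9 min.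

The runs stem from a simulated flask from invented constants.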